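The easiest setting to turn is the time, so I begin there, with these runs and questions in view.

| flask | substrate | partner | protic impurity | remark | time |
|---|---|---|---|---|---|
| gamma | 0.20 M | 0.14 M | 0.010 M | run made earlier |  |
| eta | 0.20 M | 0.22 M | 0.010 M | run made earlier |  |
| alpha | 0.30 M | 0.10 M | 0.010 M | run made earlier |  |
| flask | 0.20 M | 0.100 M | 0.0100 M |  | 15 h |

| run | time / h | target / % | substrate / % |
|---|---|---|---|
| gamma | 1.33 | 56.9 | 43.2 |
| gamma | 2.50 | 58.3 | 42.4 |
| gamma | 4.00 | 57.6 | 42.4 |
| gamma | 6.00 | 57.7 | 42.3 |
| gamma | 10.0 | 57.9 | 43.0 |
| gamma | 20.0 | 57.8 | 42.4 |
| eta | 3.00 | 85.2 | 13.8 |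
| eta | 6.00 | 86.4 | 13.2 |
| eta | 10.0 | 87.0 | 13.9 |
| eta | 12.0 | 86.4 | 13.2 |
| eta | 15.0 | 86.8 | 12.6 |
| eta | 20.0 | 85.9 | 14.1 |
| alpha | 4.00 | 29.6 | 71.2 |
| alpha | 8.00 | 28.9 | 72.7 |
| alpha | 10.0 | 28.2 | 71.7 |
| alpha | 15.0 | 29.5 | 72.4 |
| alpha | 20.0 | 27.7 | 71.2 |

(each reading ± 0.5 percentage points)

- what was read earlier has a scatter of 0.5 percentage points, one standard deviation
- candidate steps: substrate + partner -> target; 2 partner -> self-condensation product; partner + protic impurity -> quenched reagent
- the reaction counts as stopped when no species that holds the substrate changes by six tenths of a point or more over the second half of the time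

1. the state of affairs at 15 h: stopped, and by what, or still going (it is still moving / all of the substrate has reacted / the partner has run out first)
2. the target standing at 15 h, as a percentage of the substrate charged
3. amount of target if the flask were left three thousand times as long, in percent of the substrate charged

By hand, more time gives more target as long as partner remains. But the gamma run reads 56.9 % at 1.33 h and 57.8 % at 20.0 h, and the five alpha readings, taken with the partner charge of the flask, scatter around 28.8 % from 4.00 h on. So I expect the flask to have stopped by 15 h, which is later than that first alpha reading, and to hold its target afterwards.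

By hand, each target takes one partner, so more partner gives more target. Indeed, going from gamma to eta at the same substrate raises the mean target from 57.7 % to 86.3 %. Yet eta, charged with more partner than substrate, still stands with 14.1 % of its substrate unreacted, so some partner goes elsewhere, and I treat partner as the limiting reagent.

By hand, each impurity takes one partner. Alpha tests this loosely: its mean target reading accounts for 0.0863 M of its 0.10 M of partner, which leaves 0.0137 M for the impurity and self-condensation together. That is less than the 0.0200 M that two partners per impurity would take, so I keep one partner per impurity. More substrate, by hand, spreads the partner thinner, and alpha shows that low target.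

For the flask, partner charge less impurity charge, over substrate charge, gives 0.450; I call this the usable equivalents, u. Let w be the target fraction divided by u. Alpha has u = 0.300 and w = 0.959; gamma has u = 0.650 and w = 0.888; eta has u = 1.05 and w = 0.822. So w falls as u rises. A straight line between alpha and gamma gives the flask w = 0.929, and so I reckon target at 41.8 %.

The forecast says the partner has run out first, with 42 % at 15 h and 42 % in the long run: “The yield stays the same forever, since no partner remains”.

In the flask at 15 h, the partner has run out first, with 0 % of its charge left; target stands at 41.1 %, and in the long run at 41.1 %.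

    substrate + partner → target, rate k1*[substrate]*[partner]^1.5 (k = 9.49 M⁻¹·⁵ min⁻¹)
    2 partner → self-condensation product (k = 0.364 M⁻¹ min⁻¹)
    partner + protic impurity → quenched reagent (k = 35.2 M⁻¹ min⁻¹)

Already at 1.50 h the flask holds 0.308 % of its partner and 41.0 % target. Its w comes to 0.913, between those of alpha and gamma. The neighbour flask with 0.80 M of substrate has u = 0.113, and its target stands at 11.1 %.

The earlier runs and the new flask were computed on assumed constants; noise was put on by code.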